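## Analysis of the target

Target 24 is a 1-aryltetralin lignan. Ring A (C4a, C5 to C8, C8a) carries OMe at C6 and hydroxyls at C7 and C8. Ring B (C1 to C4) carries the 4-hydroxy-3-methoxyphenyl group at C1, hydroxymethyl groups (C9 on C2, C10 on C3) and a methylene at C4. The three contiguous stereocentres are (1S,2R,3R): aryl, C9 and C10 alternate faces (1,2-trans, 2,3-trans). C1 is a diarylmethine that cannot be epimerised; C2 and C3 can be adjusted whenever C9 and C10 are carbonyl groups. The sensitive groups are the 7,8-catechol next to OMe (air oxidation, above all in base) and the third phenol. Five oxygens of similar kind also have to be told apart, two staying methylated and three ending free. The hard points are the absolute configuration at C1, the all-trans array beside a peri substituent (the C8 oxygen lies next to the C1 aryl group), and the regiochemistry of ring closure in a molecule with two electron-rich rings. The strategy rests on two features. First, C4a, para to the C7 hydroxyl, is the only ring A carbon from which C4 can be reached. Second, the C8 oxygen, C8, C8a, C1, C2 and C9 are the six ring atoms of a 4-aryl-3,4-dihydrocoumarin, which separates the C8 oxygen from the C7 oxygen and lets a catalyst set C1.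

## Retrosynthetic reasoning

**24 back to 21.** The two benzyl-type and sulfonyl protecting groups are removed last (24 from 23 from 22), and the two carbinols C9 and C10 come from the diester 21. Keeping C9 and C10 as esters until late leaves C2 and C3 adjustable while C1 is fixed.

**21 back to 20.** No bond is cut; C2 and C3 of the all-trans diester 21 are reached by epimerisation of 20. Because this step sets both centres, only C1 has to be carried in from earlier compounds.

**20 back to 18 (key disconnection).** The C4–C4a bond is cut. This reverses the usual aryltetralin logic of closing at the diarylmethine: C1 is already in place and ring A has no choice of position. The forward reaction is an acid-promoted Friedel–Crafts conjugate addition of C4a to the terminal methylene carbon of the 2-methylene succinate 18, with C3 formed on ketonisation. It must choose ring A over the pendant ring, so 18 has a free C7 phenol and a tosylate on the pendant phenol.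

**18 back to 13.** The C7 phenol is unmasked from its acetal 17, and the methylene carbon C4 is attached to C3 of the succinate 13. C3 is a methylene and C2 a hindered methine, so the two ester alpha positions can be told apart.

**13 back to 11.** The C9–O bond to the C8 oxygen is re-formed: 13 is the ring-opened, O-alkylated form of lactone 11. This is where the C8 oxygen receives its own protecting group, distinct from that on the C7 oxygen.

**11 back to 8 and 9.** The C2–C3 bond is cut; the lactone enolate is alkylated by 9 anti to the aryl group. In 11 the carbonyl carbon C9 is a ring atom and the new chain is the substituent; on ring B the roles are exchanged. The 3,4-trans lactone therefore corresponds to aryl and C9 cis on ring B. Compounds 11 to 20 thus carry the C2 configuration opposite to the target, and the epimerisation to 21 is a required step.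

**8 back to 7 and 3.** The C1–aryl bond is cut; an asymmetric rhodium-catalysed conjugate addition of boronic acid 3 to coumarin 7 sets C1.

**7 back to 4; 3 back to 1.** Coumarin 7 comes from aldehyde 4 through 6; only the hydroxyl ortho to the formyl group can lactonise. Boronic acid 3 comes from the commercial phenol boronate 1 through 2.

## Alternatives that were turned down

**Alternative 1: tethered oxidative coupling of two cinnamates.**
- Disconnection: C2–C3 and C1–C8a, back to the tethered bis-cinnamate A2 (ferulate and 5-pivaloyloxyferulate on the enantiomer of anti-pentane-2,4-diol that gives the 1S product).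
- Key step: FeCl3 (trivalent iron) in aqueous acetone oxidises both phenols of A2; the carbons alpha to the ester carbonyls join and C8a closes onto C1, giving the tethered dihydronaphthalene A1.
- For it: two skeletal bonds and ring B in one step from simple acids. The 1,2-trans dihydronaphthalene is the stable arrangement, so it is stronger than the chosen route on step count and on C2.
- Against it: either ring can act as the nucleophile, and the unacylated ferulate ring is the richer one, so the wrong ring may become ring A. Phenol radical coupling has other modes (carbon–oxygen coupling). A nine-membered diolide must form. Absolute control rests on a remote diol. The C3=C4 bond still has to be reduced with 2,3-trans outcome.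
- Comparison: the chosen route is longer but fixes which ring closes (free phenol against tosylate) and sets C1 by a catalyst.

**Alternative 2: intramolecular enamine addition.**
- Disconnection: C1–C2, back to the benzhydrol aldehyde A4.
- Key step: diphenylprolinol trimethylsilyl ether and benzoic acid ionise the 4-hydroxybenzhydrol of A4, and the enamine carbon adds to C1, closing ring B to aldehyde A3.
- For it: all three stereocentres are under kinetic control, C3 carried in and C1 and C2 set together. It is stronger than the chosen route exactly where that route is weakest, because no equilibration is needed. Two identical benzyl ethers also make the end game simpler.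
- Against it: A4 needs a pentasubstituted ring A with two different carbon chains on adjacent carbons, one with a stereocentre, and this takes many steps. The ionising carbon is flanked by the C8 ether. The catalyst must be matched to the existing C3 centre. The alpha-branched aldehyde A3 can epimerise at C2.
- Comparison: the chosen route takes ring A with its substituents from a commercial benzaldehyde and separates the C7 and C8 oxygens through the lactone; it pays with a thermodynamic step for C2 and C3.

**Alternative 3: diene cycloaddition with a chiral fumarate.**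
- Disconnection: C1–C2 and C3–C4, back to the benzhydryl acetate A6 and dimenthyl fumarate A7 (enantiomer favouring the 1S,2R,3R tetralin).
- Key step: Bu4NF in MeCN removes the silyl group and the acetate of A6 in a 1,4-elimination, and the transient (E)-aryl diene on ring A adds A7 to give A5.
- For it: convergent; the 2,3-trans relation is built in by the fumarate geometry, which is stronger than the chosen route on that point. One hydrogenolysis frees all phenols and LiAlH4 removes the auxiliaries.
- Against it: the 1,2 relation depends on endo/exo orientation. Facial control by remote menthyl esters without Lewis acid activation is modest, so absolute control is by separation of diastereomers. The transient diene can dimerise. A6 needs several steps.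
- Comparison: the chosen route offers catalyst control of the absolute configuration at C1 in place of the built-in 2,3-trans relation.

Key step: step 10

Assumption on the chemistry: (S)-SEGPHOS is taken to give the (4S)-lactone 8, the mirror image of the sense established for the (R)-ligand with coumarins; otherwise the ligand enantiomer is exchanged. A compound written with an unmarked C3 is a mixture of C3 epimers.

## Route

Step 1
Reactants: 1 2-methoxy-4-(4,4,5,5-tetramethyl-1,3,2-dioxaborolan-2-yl)phenol
Product: 2 2-methoxy-4-(4,4,5,5-tetramethyl-1,3,2-dioxaborolan-2-yl)phenyl 4-methylbenzenesulfonate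
Conditions: TsCl, Et3N, DMAP (cat.), CH2Cl2, 0 °C to rt
Reagents that add atoms: 4-methylbenzenesulfonyl chloride, Cc1ccc(S(=O)(=O)Cl)cc1
Why: Sulfonylation of a phenol, which the pinacol boronate tolerates; the tosylate survives amide bases, cold methoxide and CF3SO3H, and it makes the pendant ring the poorer nucleophile in step 10.

Step 2
Reactants: 2 2-methoxy-4-(4,4,5,5-tetramethyl-1,3,2-dioxaborolan-2-yl)phenyl 4-methylbenzenesulfonate
Product: 3 [3-methoxy-4-(tosyloxy)phenyl]boronic acid
Conditions: NaIO4, NH4OAc, acetone–H2O, rt
Reagents that add atoms: water, O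
Why: Hydrolysis of the boronic ester driven by periodate cleavage of the released pinacol; the free boronic acid transmetalates to rhodium under neutral conditions and the aryl tosylate is inert.

Step 3
Reactants: 4 2,3-dihydroxy-4-methoxybenzaldehyde
Product: 6 8-hydroxy-7-methoxy-2H-chromen-2-one, via cinnamate ester 5 (not isolated)
Conditions: Ph3P=CHCO2Et, PhNEt2, reflux
Reagents that add atoms: ethyl (triphenylphosphoranylidene)acetate, CCOC(=O)C=P(c1ccccc1)(c1ccccc1)c1ccccc1
Why: Wittig olefination of the salicylaldehyde, then thermal E/Z isomerisation and lactonisation with the ortho hydroxyl; only the future C8 oxygen can close the ring, which separates it from the C7 oxygen.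

Step 4
Reactants: 6 8-hydroxy-7-methoxy-2H-chromen-2-one
Product: 7 7-methoxy-8-(methoxymethoxy)-2H-chromen-2-one
Conditions: MOMCl, i-Pr2NEt, CH2Cl2, 0 °C to rt
Reagents that add atoms: chloromethyl methyl ether, COCCl
Why: O-alkylation of the only free phenol to a methoxymethyl acetal, which is stable to the bases ahead and is removed by mild acid before the key step.

Step 5
Reactants: 7 7-methoxy-8-(methoxymethoxy)-2H-chromen-2-one; 3 [3-methoxy-4-(tosyloxy)phenyl]boronic acid
Product: 8 2-methoxy-4-[(4S)-7-methoxy-8-(methoxymethoxy)-2-oxo-3,4-dihydro-2H-chromen-4-yl]phenyl 4-methylbenzenesulfonate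
Conditions: Rh(acac)(C2H4)2 (3 mol%), (S)-SEGPHOS (3.3 mol%), 3 (3 equiv), 1,4-dioxane–H2O (10:1), 60 °C
Reagents that add atoms: none
Why: Hayashi–Miyaura asymmetric conjugate addition of an arylboronic acid to a coumarin, an established substrate class for rhodium–bisphosphine catalysts; the arylrhodium adds to C4 of the coumarin on the face chosen by the ligand and water protonates the rhodium enolate, which sets C1 (S).

Step 6
Reactants: 8 2-methoxy-4-[(4S)-7-methoxy-8-(methoxymethoxy)-2-oxo-3,4-dihydro-2H-chromen-4-yl]phenyl 4-methylbenzenesulfonate; 9 methyl bromoacetate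
Product: 11 methyl 2-[(3R,4S)-7-methoxy-8-(methoxymethoxy)-4-[3-methoxy-4-(tosyloxy)phenyl]-2-oxo-3,4-dihydro-2H-chromen-3-yl]acetate (3,4-trans), via lithium enolate 10 (not isolated)
Conditions: LiN(SiMe3)2, THF, −78 °C; then 9, −78 to −40 °C
Reagents that add atoms: none
Why: Alkylation of a lactone lithium enolate; the pseudo-axial 4-aryl group shields one face, so the electrophile enters anti and gives the 3,4-trans lactone. Since the lactone carbonyl C9 becomes a substituent on ring B, this places the C1 aryl and C9 cis there, which step 11 corrects.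

Step 7
Reactants: 11 methyl 2-[(3R,4S)-7-methoxy-8-(methoxymethoxy)-4-[3-methoxy-4-(tosyloxy)phenyl]-2-oxo-3,4-dihydro-2H-chromen-3-yl]acetate
Product: 13 dimethyl (2R)-2-[(S)-[4-methoxy-3-(methoxymethoxy)-2-{[4-(trifluoromethyl)phenyl]methoxy}phenyl][3-methoxy-4-(tosyloxy)phenyl]methyl]butanedioate, via sodium phenoxide 12 (not isolated)
Conditions: NaOMe, MeOH–THF, 0 °C; then 4-CF3C6H4CH2Br, DMF, rt
Reagents that add atoms: sodium methoxide, C[O-].[Na+]; 4-(trifluoromethyl)benzyl bromide, FC(F)(F)c1ccc(CBr)cc1
Why: Methoxide transesterifies the aryl ester and opens the lactone; the phenoxide is etherified at once (Williamson) because the free hydroxy ester would reclose. The C8 oxygen must stay an ether to keep ring A electron-rich, and the electron-poor benzyl group is chosen because it is not ionised by CF3SO3H yet is cleaved by hydrogenolysis.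

Step 8
Reactants: 13 dimethyl (2R)-2-[(S)-[4-methoxy-3-(methoxymethoxy)-2-{[4-(trifluoromethyl)phenyl]methoxy}phenyl][3-methoxy-4-(tosyloxy)phenyl]methyl]butanedioate
Product: 17 dimethyl (2S)-2-[(S)-[4-methoxy-3-(methoxymethoxy)-2-{[4-(trifluoromethyl)phenyl]methoxy}phenyl][3-methoxy-4-(tosyloxy)phenyl]methyl]-3-methylidenebutanedioate, via lithium enolate 14 (not isolated), via Mannich base 15 (not isolated), via ammonium iodide 16 (not isolated)
Conditions: LiN(i-Pr)2, THF, −78 °C; CH2=NMe2+ I−, −78 °C to rt; MeI, MeOH, rt; aq. NaHCO3, CH2Cl2, rt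
Reagents that add atoms: dimethylmethyleneiminium iodide, C=[N+](C)C.[I-]
Why: Kinetic deprotonation at the C3 methylene (the C2 proton is shielded by the diarylmethine), Mannich reaction with the iminium salt, quaternisation and E1cB elimination; the weak base in the last stage avoids migration of the double bond to C2=C3.

Step 9
Reactants: 17 dimethyl (2S)-2-[(S)-[4-methoxy-3-(methoxymethoxy)-2-{[4-(trifluoromethyl)phenyl]methoxy}phenyl][3-methoxy-4-(tosyloxy)phenyl]methyl]-3-methylidenebutanedioate
Product: 18 dimethyl (2S)-2-[(S)-[3-hydroxy-4-methoxy-2-{[4-(trifluoromethyl)phenyl]methoxy}phenyl][3-methoxy-4-(tosyloxy)phenyl]methyl]-3-methylidenebutanedioate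
Conditions: HCl (1.25 M in MeOH), rt
Reagents that add atoms: none
Why: Acid-catalysed methanolysis of the aryl methoxymethyl acetal frees the C7 phenol; the tosylate, the benzyl-type ether, the methyl esters and the acrylate are stable to dilute acid in methanol.

Step 10
Reactants: 18 dimethyl (2S)-2-[(S)-[3-hydroxy-4-methoxy-2-{[4-(trifluoromethyl)phenyl]methoxy}phenyl][3-methoxy-4-(tosyloxy)phenyl]methyl]-3-methylidenebutanedioate
Product: 20 dimethyl (1S,2S)-7-hydroxy-6-methoxy-1-[3-methoxy-4-(tosyloxy)phenyl]-8-{[4-(trifluoromethyl)phenyl]methoxy}tetralin-2,3-dicarboxylate (aryl cis to the C2 ester; C3 epimers), via ester enol 19 (not isolated)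
Conditions: CF3SO3H (0.5 equiv), (CF3)2CHOH (0.02 M), 0 °C to rt
Reagents that add atoms: none
Why: CF3SO3H in the strongly hydrogen-bond-donating solvent protonates the C10 ester carbonyl of the 2-methylene succinate and makes the terminal methylene carbon C4 electrophilic; C4a attacks it, the arenium ion loses its proton and the ester enol 19 ketonises. The closest known reaction type is the Brønsted-acid-promoted intramolecular Friedel–Crafts conjugate addition (hydroarylation) of acrylates by electron-rich arenes. Ring B closes in the 6-endo-trig mode, since C3=C4 lies inside the new ring. The new stereocentre C3 arises on ketonisation of 19 under substrate control (proton expected anti to the neighbouring C2 ester); this outcome is not relied on, and C3 is settled with C2 in step 11. The step must choose between the two aryl groups on C1, because the pendant ring could close through its carbon para to OMe to give an isomeric tetralin. Ring A has the free C7 hydroxyl para to C4a, held in the ring plane between its two neighbours and so a full donor, whereas the pendant ring has the electron-withdrawing tosylate meta to its reactive carbon. On ring A itself there is no choice, since C5 cannot reach C4. The C8 oxygen is an ether because a sulfonate or ester there, meta to C4a, would cancel the advantage of ring A; the electron-poor benzyl group keeps that ether from ionising in the acid.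

Step 11
Reactants: 20 dimethyl (1S,2S)-7-hydroxy-6-methoxy-1-[3-methoxy-4-(tosyloxy)phenyl]-8-{[4-(trifluoromethyl)phenyl]methoxy}tetralin-2,3-dicarboxylate (C3 epimers)
Product: 21 dimethyl (1S,2R,3R)-7-hydroxy-6-methoxy-1-[3-methoxy-4-(tosyloxy)phenyl]-8-{[4-(trifluoromethyl)phenyl]methoxy}-1,2,3,4-tetrahydronaphthalene-2,3-dicarboxylate (all-trans)
Conditions: NaOMe (3 equiv), MeOH–THF, rt, Ar
Reagents that add atoms: none
Why: Base-mediated epimerisation through the ester enolates at C2 and C3, with C1 not acidic; it should converge on the all-trans diester, the usual thermodynamic isomer of 1-aryltetralin-2,3-dicarboxylates. Methoxide matches the methyl esters, and the aryl tosylate is expected to survive at room temperature.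

Step 12
Reactants: 21 dimethyl (1S,2R,3R)-7-hydroxy-6-methoxy-1-[3-methoxy-4-(tosyloxy)phenyl]-8-{[4-(trifluoromethyl)phenyl]methoxy}-1,2,3,4-tetrahydronaphthalene-2,3-dicarboxylate
Product: 22 4-[(1S,2R,3R)-7-hydroxy-2,3-bis(hydroxymethyl)-6-methoxy-8-{[4-(trifluoromethyl)phenyl]methoxy}-1,2,3,4-tetrahydronaphthalen-1-yl]-2-methoxyphenyl 4-methylbenzenesulfonate
Conditions: LiAlH4, THF, 0 °C; aq. NaOH work-up
Reagents that add atoms: none
Why: Hydride reduction of both esters to primary alcohols, after which no centre can epimerise; at 0 °C the aryl tosylate should largely survive, and any tosylate lost here converges in step 13.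

Step 13
Reactants: 22 4-[(1S,2R,3R)-7-hydroxy-2,3-bis(hydroxymethyl)-6-methoxy-8-{[4-(trifluoromethyl)phenyl]methoxy}-1,2,3,4-tetrahydronaphthalen-1-yl]-2-methoxyphenyl 4-methylbenzenesulfonate
Product: 23 (1S,2R,3R)-1-(4-hydroxy-3-methoxyphenyl)-2,3-bis(hydroxymethyl)-6-methoxy-8-{[4-(trifluoromethyl)phenyl]methoxy}-1,2,3,4-tetrahydronaphthalen-7-ol
Conditions: KOH, MeOH–H2O, 65 °C, Ar; then aq. NH4Cl
Reagents that add atoms: none
Why: Alkaline hydrolysis of the aryl sulfonate by attack at sulfur; nothing else in 22 is hydrolysable, and the catechol is still masked as its mono-ether, so base is tolerated under argon.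

Step 14
Reactants: 23 (1S,2R,3R)-1-(4-hydroxy-3-methoxyphenyl)-2,3-bis(hydroxymethyl)-6-methoxy-8-{[4-(trifluoromethyl)phenyl]methoxy}-1,2,3,4-tetrahydronaphthalen-7-ol
Product: 24 (1S,2R,3R)-1-(4-hydroxy-3-methoxyphenyl)-2,3-bis(hydroxymethyl)-6-methoxy-1,2,3,4-tetrahydronaphthalene-7,8-diol (target)
Conditions: H2 (1 atm), Pd/C, MeOH–EtOAc, rt
Reagents that add atoms: none
Why: Hydrogenolysis of the aryl benzyl-type ether; a neutral, reducing last step suits the oxidation-prone 7,8-catechol.

## Compound list

1 | 2-methoxy-4-(4,4,5,5-tetramethyl-1,3,2-dioxaborolan-2-yl)phenol | COc1cc(B2OC(C)(C)C(C)(C)O2)ccc1O | starting material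
2 | 2-methoxy-4-(4,4,5,5-tetramethyl-1,3,2-dioxaborolan-2-yl)phenyl 4-methylbenzenesulfonate | COc1cc(B2OC(C)(C)C(C)(C)O2)ccc1OS(=O)(=O)c1ccc(C)cc1 | intermediate
3 | [3-methoxy-4-(tosyloxy)phenyl]boronic acid | COc1cc(B(O)O)ccc1OS(=O)(=O)c1ccc(C)cc1 | intermediate
4 | 2,3-dihydroxy-4-methoxybenzaldehyde | COc1ccc(C=O)c(O)c1O | starting material
5 | ethyl (E)-3-(2,3-dihydroxy-4-methoxyphenyl)prop-2-enoate | CCOC(=O)/C=C/c1ccc(OC)c(O)c1O | intermediate (not isolated)
6 | 8-hydroxy-7-methoxy-2H-chromen-2-one | COc1ccc2C=CC(=O)Oc2c1O | intermediate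
7 | 7-methoxy-8-(methoxymethoxy)-2H-chromen-2-one | COCOc1c(OC)ccc2C=CC(=O)Oc12 | intermediate
8 | 2-methoxy-4-[(4S)-7-methoxy-8-(methoxymethoxy)-2-oxo-3,4-dihydro-2H-chromen-4-yl]phenyl 4-methylbenzenesulfonate | COc1cc([C@@H]2CC(=O)Oc3c2ccc(OC)c3OCOC)ccc1OS(=O)(=O)c1ccc(C)cc1 | intermediate
9 | methyl bromoacetate | COC(=O)CBr | starting material
10 | lithium enolate of lactone 8 | [Li+].[O-]C1=C[C@@H](c2ccc(OS(=O)(=O)c3ccc(C)cc3)c(OC)c2)c2ccc(OC)c(OCOC)c2O1 | intermediate (not isolated)
11 | methyl 2-[(3R,4S)-7-methoxy-8-(methoxymethoxy)-4-[3-methoxy-4-(tosyloxy)phenyl]-2-oxo-3,4-dihydro-2H-chromen-3-yl]acetate (3,4-trans) | COc1cc([C@@H]2[C@@H](CC(=O)OC)C(=O)Oc3c2ccc(OC)c3OCOC)ccc1OS(=O)(=O)c1ccc(C)cc1 | intermediate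
12 | sodium phenoxide of the ring-opened dimethyl succinate (C1 and C2 as in 11) | COc1cc([C@@H](c2ccc(OC)c(OCOC)c2[O-])[C@@H](CC(=O)OC)C(=O)OC)ccc1OS(=O)(=O)c1ccc(C)cc1.[Na+] | intermediate (not isolated)
13 | dimethyl (2R)-2-[(S)-[4-methoxy-3-(methoxymethoxy)-2-{[4-(trifluoromethyl)phenyl]methoxy}phenyl][3-methoxy-4-(tosyloxy)phenyl]methyl]butanedioate | COc1cc([C@@H](c2ccc(OC)c(OCOC)c2OCc2ccc(C(F)(F)F)cc2)[C@@H](CC(=O)OC)C(=O)OC)ccc1OS(=O)(=O)c1ccc(C)cc1 | intermediate
14 | lithium C3 enolate of 13 | COc1cc([C@@H](c2ccc(OC)c(OCOC)c2OCc2ccc(C(F)(F)F)cc2)[C@@H](C=C([O-])OC)C(=O)OC)ccc1OS(=O)(=O)c1ccc(C)cc1.[Li+] | intermediate (not isolated)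
15 | 3-[(dimethylamino)methyl] derivative of 13 (C3 epimers) | COc1cc([C@@H](c2ccc(OC)c(OCOC)c2OCc2ccc(C(F)(F)F)cc2)[C@@H](C(CN(C)C)C(=O)OC)C(=O)OC)ccc1OS(=O)(=O)c1ccc(C)cc1 | intermediate (not isolated)
16 | 3-[(trimethylammonio)methyl] derivative of 13, iodide (C3 epimers) | COc1cc([C@@H](c2ccc(OC)c(OCOC)c2OCc2ccc(C(F)(F)F)cc2)[C@@H](C(C[N+](C)(C)C)C(=O)OC)C(=O)OC)ccc1OS(=O)(=O)c1ccc(C)cc1.[I-] | intermediate (not isolated)
17 | dimethyl (2S)-2-[(S)-[4-methoxy-3-(methoxymethoxy)-2-{[4-(trifluoromethyl)phenyl]methoxy}phenyl][3-methoxy-4-(tosyloxy)phenyl]methyl]-3-methylidenebutanedioate | COc1cc([C@@H](c2ccc(OC)c(OCOC)c2OCc2ccc(C(F)(F)F)cc2)[C@H](C(=O)OC)C(=C)C(=O)OC)ccc1OS(=O)(=O)c1ccc(C)cc1 | intermediate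
18 | dimethyl (2S)-2-[(S)-[3-hydroxy-4-methoxy-2-{[4-(trifluoromethyl)phenyl]methoxy}phenyl][3-methoxy-4-(tosyloxy)phenyl]methyl]-3-methylidenebutanedioate (key-step precursor) | COc1cc([C@@H](c2ccc(OC)c(O)c2OCc2ccc(C(F)(F)F)cc2)[C@H](C(=O)OC)C(=C)C(=O)OC)ccc1OS(=O)(=O)c1ccc(C)cc1 | intermediate
19 | C10 ester enol of the cyclised tetralin (C1 and C2 as in 18) | COc1cc([C@H]2c3c(cc(OC)c(O)c3OCc3ccc(C(F)(F)F)cc3)CC(=C(O)OC)[C@H]2C(=O)OC)ccc1OS(=O)(=O)c1ccc(C)cc1 | intermediate (not isolated)
20 | dimethyl (1S,2S)-7-hydroxy-6-methoxy-1-[3-methoxy-4-(tosyloxy)phenyl]-8-{[4-(trifluoromethyl)phenyl]methoxy}-1,2,3,4-tetrahydronaphthalene-2,3-dicarboxylate, aryl and C2 ester cis, mixture of C3 epimers (key-step product) | COc1cc([C@H]2c3c(cc(OC)c(O)c3OCc3ccc(C(F)(F)F)cc3)CC(C(=O)OC)[C@H]2C(=O)OC)ccc1OS(=O)(=O)c1ccc(C)cc1 | intermediate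
21 | dimethyl (1S,2R,3R)-7-hydroxy-6-methoxy-1-[3-methoxy-4-(tosyloxy)phenyl]-8-{[4-(trifluoromethyl)phenyl]methoxy}-1,2,3,4-tetrahydronaphthalene-2,3-dicarboxylate (all-trans) | COc1cc([C@H]2c3c(cc(OC)c(O)c3OCc3ccc(C(F)(F)F)cc3)C[C@@H](C(=O)OC)[C@@H]2C(=O)OC)ccc1OS(=O)(=O)c1ccc(C)cc1 | intermediate
22 | 4-[(1S,2R,3R)-7-hydroxy-2,3-bis(hydroxymethyl)-6-methoxy-8-{[4-(trifluoromethyl)phenyl]methoxy}-1,2,3,4-tetrahydronaphthalen-1-yl]-2-methoxyphenyl 4-methylbenzenesulfonate | COc1cc([C@H]2c3c(cc(OC)c(O)c3OCc3ccc(C(F)(F)F)cc3)C[C@@H](CO)[C@@H]2CO)ccc1OS(=O)(=O)c1ccc(C)cc1 | intermediate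
23 | (1S,2R,3R)-1-(4-hydroxy-3-methoxyphenyl)-2,3-bis(hydroxymethyl)-6-methoxy-8-{[4-(trifluoromethyl)phenyl]methoxy}-1,2,3,4-tetrahydronaphthalen-7-ol | COc1cc([C@H]2c3c(cc(OC)c(O)c3OCc3ccc(C(F)(F)F)cc3)C[C@@H](CO)[C@@H]2CO)ccc1O | intermediate
24 | (1S,2R,3R)-1-(4-hydroxy-3-methoxyphenyl)-2,3-bis(hydroxymethyl)-6-methoxy-1,2,3,4-tetrahydronaphthalene-7,8-diol | COc1cc([C@H]2c3c(cc(OC)c(O)c3O)C[C@@H](CO)[C@@H]2CO)ccc1O | target

## Step count and uncertain steps

Total: 14 steps. Longest linear sequence: 12 steps (from 4 through steps 3 to 14; equally from 1 through steps 1, 2 and 5 to 14).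

**Step 10 (key step).**
- What may go wrong: closure through the pendant ring (its carbon para to OMe) in competition with ring A; acid cleavage of the C8 ether followed by C-alkylation of ring A by the released benzyl cation; intermolecular alkylation at C5; or migration of the double bond into C2=C3 before closure, after which no cyclisation is possible.
- Fallback (radical instead of cationic closure of the same bond), setting out from 18 and rejoining at 20: N-bromosuccinimide in MeCN at 0 °C brominates ring A para to the free phenol, at C4a, to give the aryl bromide F1 (C1 and C2 as in 18). Bu3SnH with azobisisobutyronitrile in toluene at 90 °C then generates the C4a aryl radical, which adds 6-endo-trig to the unsubstituted terminus of the acrylate. The resulting alpha-ester radical is reduced by the tin hydride to 20. The halogen fixes the site of closure, so the pendant ring cannot take part, and no acid is present.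

**Step 11 (equilibration).**
- What may go wrong: the epimerisation may stop at a mixture or settle on an isomer other than all-trans. The C8 ether pushes the C1 aryl group toward the pseudo-axial position, which removes part of the usual advantage of the all-equatorial diester. Attack of methoxide on the tosylate is a second concern.
- Fallback (directed hydrogenation in place of thermodynamic control), setting out from 20 and rejoining at 22: DDQ in 1,4-dioxane dehydrogenates C3–C4 through the quinone methide of the C7 phenol, and DBU then brings C2 into the trans arrangement of 1-aryl-1,2-dihydronaphthalenes, giving the dihydronaphthalene diester F2. i-Bu2AlH in CH2Cl2 at −78 °C reduces both esters to the unsaturated diol F3. Hydrogenation with [Ir(cod)(PCy3)(py)]PF6 under H2 in CH2Cl2, directed by the C9 hydroxyl, delivers hydrogen to C3 on the face of C9, placing C10 trans to it, and gives 22.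

**Step 8 (alpha-methylenation).**
- What may go wrong: competing deprotonation at C2, or migration of the new double bond into conjugation at C2=C3 during the elimination.
- Fallback (thermodynamic acylation instead of kinetic enolisation), setting out from 13 and rejoining at 17: Claisen condensation with dimethyl oxalate (NaOMe, THF, rt) can only persist at the C3 methylene, where the product remains enolisable, and gives the methoxalyl diester F4. Aqueous formaldehyde with K2CO3 then gives aldol addition and loss of the oxalyl group, forming the methylene compound 17. Any epimerisation at C2 on this path is absorbed by step 11.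

**Step 5 (rhodium addition).**
- What may go wrong: slow addition to the coumarin with competing protodeboronation of 3, or insufficient facial selectivity with the C8 acetal beside the lactone oxygen.
- Fallback (arylation first, asymmetric reduction second), setting out from 7 and 3 and rejoining at 8: oxidative Heck arylation with Pd(OAc)2 (divalent palladium), 1,10-phenanthroline and O2 in DMF gives the 4-arylcoumarin F5. Copper hydride conjugate reduction (Cu(OAc)2, the DTBM-SEGPHOS enantiomer that gives the 4S lactone, (EtO)2MeSiH, t-BuOH, toluene) then gives 8.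

**Step 14 (hydrogenolysis).**
- What may go wrong: slow hydrogenolysis of the electron-poor benzyl ether, or air oxidation of the freed catechol during isolation.
- Fallback (electron transfer instead of hydrogenolysis), setting out from 22 and rejoining at 24: excess lithium naphthalenide in THF at −78 °C cleaves both the aryl tosylate and the trifluoromethylbenzyl ether, with acidic work-up under argon. This replaces steps 13 and 14 and makes no new compound.

## Further compounds

F1 | step 10 | dimethyl 2-[[6-bromo-3-hydroxy-4-methoxy-2-{[4-(trifluoromethyl)phenyl]methoxy}phenyl][3-methoxy-4-(tosyloxy)phenyl]methyl]-3-methylidenebutanedioate (C1 and C2 as in 18) | COc1cc([C@@H](c2c(Br)cc(OC)c(O)c2OCc2ccc(C(F)(F)F)cc2)[C@H](C(=O)OC)C(=C)C(=O)OC)ccc1OS(=O)(=O)c1ccc(C)cc1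
F2 | step 11 | dimethyl (1S,2R)-7-hydroxy-6-methoxy-1-[3-methoxy-4-(tosyloxy)phenyl]-8-{[4-(trifluoromethyl)phenyl]methoxy}-1,2-dihydronaphthalene-2,3-dicarboxylate | COc1cc([C@H]2c3c(cc(OC)c(O)c3OCc3ccc(C(F)(F)F)cc3)C=C(C(=O)OC)[C@@H]2C(=O)OC)ccc1OS(=O)(=O)c1ccc(C)cc1
F3 | step 11 | 4-[(1S,2R)-7-hydroxy-2,3-bis(hydroxymethyl)-6-methoxy-8-{[4-(trifluoromethyl)phenyl]methoxy}-1,2-dihydronaphthalen-1-yl]-2-methoxyphenyl 4-methylbenzenesulfonate | COc1cc([C@H]2c3c(cc(OC)c(O)c3OCc3ccc(C(F)(F)F)cc3)C=C(CO)[C@@H]2CO)ccc1OS(=O)(=O)c1ccc(C)cc1
F4 | step 8 | 3-(2-methoxy-2-oxoacetyl) derivative of 13 (C3 epimers, enolisable) | COc1cc([C@@H](c2ccc(OC)c(OCOC)c2OCc2ccc(C(F)(F)F)cc2)[C@@H](C(C(=O)C(=O)OC)C(=O)OC)C(=O)OC)ccc1OS(=O)(=O)c1ccc(C)cc1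
F5 | step 5 | 2-methoxy-4-[7-methoxy-8-(methoxymethoxy)-2-oxo-2H-chromen-4-yl]phenyl 4-methylbenzenesulfonate | COc1cc(C2=CC(=O)Oc3c2ccc(OC)c3OCOC)ccc1OS(=O)(=O)c1ccc(C)cc1
F0 | step 14 | none | none
A1 | alternative 1 | tethered 1-aryl-1,2-dihydronaphthalene-2,3-dicarboxylate, nine-membered diolide with anti-pentane-2,4-diol, 8-pivalate (diol stereocentres left unspecified in the SMILES of A1 and A2) | COc1cc([C@H]2c3c(cc(OC)c(O)c3OC(=O)C(C)(C)C)C=C4C(=O)OC(C)CC(C)OC(=O)[C@H]24)ccc1O
A2 | alternative 1 | anti-pentane-2,4-diyl mixed diester of (E)-ferulic acid and (E)-4-hydroxy-3-methoxy-5-(pivaloyloxy)cinnamic acid | CC(C)(C)C(=O)Oc1cc(/C=C/C(=O)OC(C)CC(C)OC(=O)/C=C/c2ccc(O)c(OC)c2)cc(OC)c1O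
A3 | alternative 2 | 1-aryltetralin-2-carbaldehyde with tert-butyldimethylsilyloxymethyl at C3 and benzyl ethers at C7 and C8 | COc1cc([C@H]2c3c(cc(OC)c(OCc4ccccc4)c3OCc3ccccc3)C[C@@H](CO[Si](C)(C)C(C)(C)C)[C@@H]2C=O)ccc1O
A4 | alternative 2 | 4-hydroxybenzhydrol with the 4-oxobutyl chain on ring A (silyloxymethyl at C3; carbinol epimers) | COc1cc(C(O)c2c(C[C@@H](CO[Si](C)(C)C(C)(C)C)CC=O)cc(OC)c(OCc3ccccc3)c2OCc2ccccc2)ccc1O
A5 | alternative 3 | dimenthyl 1-aryltetralin-2,3-dicarboxylate, tri-O-benzyl | COc1cc([C@H]2c3c(cc(OC)c(OCc4ccccc4)c3OCc3ccccc3)C[C@@H](C(=O)OC3CC(C)CCC3C(C)C)[C@@H]2C(=O)OC2CC(C)CCC2C(C)C)ccc1OCc1ccccc1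
A6 | alternative 3 | ring A benzhydryl acetate with ortho (trimethylsilyl)methyl group, tri-O-benzyl | COc1cc(C(OC(C)=O)c2c(C[Si](C)(C)C)cc(OC)c(OCc3ccccc3)c2OCc2ccccc2)ccc1OCc1ccccc1
A7 | alternative 3 | dimenthyl fumarate (one enantiomer; menthyl stereocentres left unmarked here and in A5) | O=C(/C=C/C(=O)OC1CC(C)CCC1C(C)C)OC1CC(C)CCC1C(C)C
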